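**Strategy.** The target is read as a ring-contracted flavanone. The C3–C3a bond of the dihydrofuran ring (O1–C2–C3–C3a–C7a) is made by a 1,2-shift of ring A carbon C4a of (S)-7-allyloxy-3′,4′,5′-trimethoxyflavanone from the carbonyl carbon C4 to C3, triggered by an aryl-λ3-iodane. In one operation the pyranone contracts, the extruded C4 becomes a C3 ester (later the C3 methyl), and the trans C2/C3 relation is set. The step exploits the C6 oxygen para to C3a, which makes ring A the best migrating group, and the adjacent C2(aryl)/C3 pair. A final Claisen shift moves the allyl group from O6 to C5.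

Key step: step 3

Assumption: in step 2 the (S,S) diene ligand is taken to deliver the aryl group to the face that gives (2S), by analogy with its sense of induction on 2-cyclohexenone; should the sense prove opposite, the (R,R) ligand is used with no other change.

**Step 1**
Reactants: 1 7-hydroxychromone; 2 allyl bromide
Product: 3 7-(allyloxy)-4H-chromen-4-one
Conditions: K2CO3, acetone, reflux
Reagents that add atoms: allyl bromide, C=CCBr
Why: Williamson etherification of the only acidic site, the 7-OH (a vinylogous carboxylic acid), should give the allyl ether that serves both as phenol protection and as the later Claisen substrate.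

**Step 2**
Reactants: 3 7-(allyloxy)-4H-chromen-4-one; 4 (3,4,5-trimethoxyphenyl)boronic acid
Product: 5 (2S)-7-(allyloxy)-2-(3,4,5-trimethoxyphenyl)chroman-4-one
Conditions: [RhCl(C2H4)2]2 (cat.), (1S,4S)-2,5-diphenylbicyclo[2.2.2]octa-2,5-diene (cat.), aq. KOH (cat.), 4 (2–3 equiv), toluene/H2O, 40 °C
Reagents that add atoms: (3,4,5-trimethoxyphenyl)boronic acid, COc1cc(B(O)O)cc(OC)c1OC
Why: Hayashi–Miyaura rhodium-catalysed asymmetric 1,4-addition, in which the aryl-rhodium species adds to C2 of the chromone enone on the face left open by the chiral diene, setting C2 as (S), and hydrolysis of the rhodium enolate releases the flavanone.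

**Step 3**
Reactants: 5 (2S)-7-(allyloxy)-2-(3,4,5-trimethoxyphenyl)chroman-4-one
Product: 8 methyl (2S,3S)-6-(allyloxy)-2-(3,4,5-trimethoxyphenyl)-2,3-dihydrobenzofuran-3-carboxylate, via methyl enol ether 6 (not isolated), via trans-iodane ketal 7 (not isolated)
Conditions: PhI(OAc)2 (1.1 equiv), conc. H2SO4, HC(OMe)3, rt
Reagents that add atoms: trimethyl orthoformate, COC(OC)OC
Why: H2SO4/HC(OMe)3 turns ketone 5 into methyl enol ether 6, whose C3 attacks the trivalent iodine of PhI(OAc)2 on the face anti to the C2 aryl group, and methanol capture gives the 2,3-trans λ3-iodane ketal 7. Its equatorial C3–I bond lies antiperiplanar to the C4–C4a ring bond, so ring A carbon C4a shifts from C4 to C3 as iodobenzene leaves (1,2-aryl shift through a bridged phenonium-type transition state), which forms the C3–C3a bond, and the dimethoxycarbenium ion left at the old C4 collapses to the methyl ester. This is the known hypervalent-iodine oxidative ring contraction of flavanones to methyl trans-2-aryl-2,3-dihydrobenzofuran-3-carboxylates. The five-membered ring closes by contraction of the six-membered pyranone, formally a 3-exo-tet attack of the arene ipso carbon on C3 followed by cleavage of the C4–C4a bond. The C3 stereocenter is set by invertive displacement of the trans iodane under control of the C2 stereocenter, which places the ester trans to the aryl group (also the thermodynamic arrangement at this epimerisable carbon), while C2 itself is not touched. The step needs migration of ring A in preference to the 2-aryl group (isoflavone path), elimination (flavone) or attack on the allyl alkene; the C7 allyloxy group para to C4a and the ring oxygen ortho to it make ring A the best migrating group, the diequatorial geometry aligns only the C4–C4a bond, and the enol ether is far more nucleophilic than the allyl ether alkene.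

**Step 4**
Reactants: 8 methyl (2S,3S)-6-(allyloxy)-2-(3,4,5-trimethoxyphenyl)-2,3-dihydrobenzofuran-3-carboxylate
Product: 9 [(2S,3R)-6-(allyloxy)-2-(3,4,5-trimethoxyphenyl)-2,3-dihydrobenzofuran-3-yl]methanol
Conditions: LiAlH4, THF, 0 °C; Fieser work-up
Reagents that add atoms: none
Why: Hydride reduction of the ester to the primary alcohol should leave the aryl ethers and the alkene untouched, and the trans arrangement is the stable one, so no stereocenter is at risk (the C3 descriptor changes only by priority).

**Step 5**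
Reactants: 9 [(2S,3R)-6-(allyloxy)-2-(3,4,5-trimethoxyphenyl)-2,3-dihydrobenzofuran-3-yl]methanol
Product: 11 (2S,3S)-6-(allyloxy)-3-methyl-2-(3,4,5-trimethoxyphenyl)-2,3-dihydrobenzofuran, via primary mesylate 10 (not isolated)
Conditions: MsCl, Et3N, THF, 0 °C; filter under Ar; then LiEt3BH (THF), 0 °C to rt; aq. NH4Cl
Reagents that add atoms: none
Why: Sulfonylation followed by SN2 hydride displacement (deoxygenation of a primary alcohol via its mesylate) should give the C3 methyl group, direct hydride attack on the primary carbon outrunning participation by ring A, with no stereocenter touched.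

**Step 6**
Reactants: 11 (2S,3S)-6-(allyloxy)-3-methyl-2-(3,4,5-trimethoxyphenyl)-2,3-dihydrobenzofuran
Product: 13 (2S,3S)-5-allyl-3-methyl-2-(3,4,5-trimethoxyphenyl)-2,3-dihydrobenzofuran-6-ol, via ortho-dienone 12 (not isolated)
Conditions: N,N-diethylaniline, 190 °C, sealed tube, Ar
Reagents that add atoms: none
Why: Aromatic Claisen rearrangement ([3,3]-sigmatropic shift, then tautomerisation of the dienone) should deliver the allyl group to C5, the ortho position para to the ring oxygen and remote from the ring fusion (the site at which 6-oxygenated 2,3-dihydrobenzofurans react), freeing the C6 phenol in the same step.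

**Compound list**
1 | 7-hydroxy-4H-chromen-4-one (7-hydroxychromone) | O=c1ccoc2cc(O)ccc12 | starting material
2 | allyl bromide (3-bromoprop-1-ene) | C=CCBr | starting material
3 | 7-(allyloxy)-4H-chromen-4-one | C=CCOc1ccc2c(c1)occc2=O | intermediate
4 | (3,4,5-trimethoxyphenyl)boronic acid | COc1cc(B(O)O)cc(OC)c1OC | starting material
5 | (2S)-7-(allyloxy)-2-(3,4,5-trimethoxyphenyl)chroman-4-one | C=CCOc1ccc2c(c1)O[C@H](c1cc(OC)c(OC)c(OC)c1)CC2=O | intermediate
6 | (2S)-7-(allyloxy)-4-methoxy-2-(3,4,5-trimethoxyphenyl)-2H-chromene (methyl enol ether) | C=CCOc1ccc2c(c1)O[C@H](c1cc(OC)c(OC)c(OC)c1)C=C2OC | intermediate (not isolated)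
7 | (2R,3R)-3-[acetoxy(phenyl)-λ3-iodanyl]-7-(allyloxy)-4,4-dimethoxy-2-(3,4,5-trimethoxyphenyl)chroman (iodine trans to the C2 aryl group) | C=CCOc1ccc2c(c1)O[C@H](c1cc(OC)c(OC)c(OC)c1)[C@@H](I(OC(C)=O)c1ccccc1)C2(OC)OC | intermediate (not isolated)
8 | methyl (2S,3S)-6-(allyloxy)-2-(3,4,5-trimethoxyphenyl)-2,3-dihydrobenzofuran-3-carboxylate (2,3-trans) | C=CCOc1ccc2c(c1)O[C@H](c1cc(OC)c(OC)c(OC)c1)[C@H]2C(=O)OC | intermediate
9 | [(2S,3R)-6-(allyloxy)-2-(3,4,5-trimethoxyphenyl)-2,3-dihydrobenzofuran-3-yl]methanol (2,3-trans) | C=CCOc1ccc2c(c1)O[C@H](c1cc(OC)c(OC)c(OC)c1)[C@H]2CO | intermediate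
10 | [(2S,3R)-6-(allyloxy)-2-(3,4,5-trimethoxyphenyl)-2,3-dihydrobenzofuran-3-yl]methyl methanesulfonate | C=CCOc1ccc2c(c1)O[C@H](c1cc(OC)c(OC)c(OC)c1)[C@H]2COS(C)(=O)=O | intermediate (not isolated)
11 | (2S,3S)-6-(allyloxy)-3-methyl-2-(3,4,5-trimethoxyphenyl)-2,3-dihydrobenzofuran (2,3-trans) | C=CCOc1ccc2c(c1)O[C@H](c1cc(OC)c(OC)c(OC)c1)[C@H]2C | intermediate
12 | (2S,3S)-5-allyl-3-methyl-2-(3,4,5-trimethoxyphenyl)-3,5-dihydrobenzofuran-6(2H)-one (ortho-dienone, C5 unassigned) | C=CCC1C=C2C(=CC1=O)O[C@H](c1cc(OC)c(OC)c(OC)c1)[C@H]2C | intermediate (not isolated)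
13 | (2S,3S)-5-allyl-3-methyl-2-(3,4,5-trimethoxyphenyl)-2,3-dihydrobenzofuran-6-ol (2,3-trans) | C=CCc1cc2c(cc1O)O[C@H](c1cc(OC)c(OC)c(OC)c1)[C@H]2C | target

**Total step count:** 6
**Longest linear sequence:** 6 steps (1 → 3 → 5 → 8 → 9 → 11 → 13)

**Steps most likely to fail**

Step 3 (key step). What may go wrong: migration of the trimethoxyphenyl group or elimination to the flavone instead of the ring A shift, acid-induced opening of the pyranone that erodes the C2 configuration, or attack of the iodane on the allyl ether alkene. The fallback sets out from 5 and comes back at 8, replacing the oxidative shift by a photochemical Wolff ring contraction that forms the same C3–C3a bond. Flavanone 5 would be acylated at C3 (LiN(SiMe3)2, THF, −78 °C; CF3CO2CH2CF3) to (2S)-7-(allyloxy)-3-(trifluoroacetyl)-2-(3,4,5-trimethoxyphenyl)chroman-4-one F1. Detrifluoroacetylative diazo transfer (MsN3, Et3N, MeCN, rt) should then give (2R)-7-(allyloxy)-3-diazo-2-(3,4,5-trimethoxyphenyl)chroman-4-one F2, in which C2 is spatially unchanged and only the descriptor differs. Irradiation (365 nm, MeOH, rt) should expel dinitrogen and shift ring A carbon C4a from C4 to the carbene carbon C3, giving the ketene (2R)-6-(allyloxy)-3-(oxomethylidene)-2-(3,4,5-trimethoxyphenyl)-2,3-dihydrobenzofuran F3. Methanol traps it as ester 8 together with its cis epimer, methyl (2S,3R)-6-(allyloxy)-2-(3,4,5-trimethoxyphenyl)-2,3-dihydrobenzofuran-3-carboxylate F4, and NaOMe in MeOH at rt should funnel F4 into the trans ester 8.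

Step 6. What may go wrong: migration of the allyl group to C7 instead of C5 (poor regioselectivity), or thermal erosion at the benzylic C2–O bond. The fallback sets out from 11 and comes back at 13, replacing the sigmatropic shift by electrophilic halogenation and cross-coupling. Deallylation (Pd(PPh3)4 cat., morpholine, THF, rt) should give (2S,3S)-3-methyl-2-(3,4,5-trimethoxyphenyl)-2,3-dihydrobenzofuran-6-ol F5. Bromination at C5, the position ortho to the hydroxyl and para to the ring oxygen (NBS, MeCN, −20 °C), should give (2S,3S)-5-bromo-3-methyl-2-(3,4,5-trimethoxyphenyl)-2,3-dihydrobenzofuran-6-ol F6. Stille allylation (allyltributylstannane, Pd(PPh3)4, LiCl, DMF, 90 °C) should then give 13.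

Step 2. What may go wrong: poor facial selectivity at C2, over-addition of the aryl-rhodium species to the ketone of 5, or base-induced opening of the chromone. The fallback sets out from 3 and comes back at 5, replacing asymmetric catalysis by a kinetic resolution. Addition of 4 with achiral [Rh(OH)(cod)]2 (dioxane/H2O, 50 °C) should give racemic 7-(allyloxy)-2-(3,4,5-trimethoxyphenyl)chroman-4-one F7. Noyori-type asymmetric transfer hydrogenation (RuCl(p-cymene)[(R,R)-TsDPEN], HCO2H/Et3N, EtOAc, rt, about half conversion) should reduce the (R)-ketone to (2R,4R)-7-(allyloxy)-2-(3,4,5-trimethoxyphenyl)chroman-4-ol F8 and leave (S)-ketone 5, which is separated by chromatography. The same resolution can upgrade scalemic 5 from step 2.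

**Further compounds**
F1 | step 3 | (2S)-7-(allyloxy)-3-(trifluoroacetyl)-2-(3,4,5-trimethoxyphenyl)chroman-4-one | C=CCOc1ccc2c(c1)O[C@H](c1cc(OC)c(OC)c(OC)c1)C(C(=O)C(F)(F)F)C2=O
F2 | step 3 | (2R)-7-(allyloxy)-3-diazo-2-(3,4,5-trimethoxyphenyl)chroman-4-one | C=CCOc1ccc2c(c1)O[C@H](c1cc(OC)c(OC)c(OC)c1)C(=[N+]=[N-])C2=O
F3 | step 3 | (2R)-6-(allyloxy)-3-(oxomethylidene)-2-(3,4,5-trimethoxyphenyl)-2,3-dihydrobenzofuran | C=CCOc1ccc2c(c1)O[C@H](c1cc(OC)c(OC)c(OC)c1)C2=C=O
F4 | step 3 | methyl (2S,3R)-6-(allyloxy)-2-(3,4,5-trimethoxyphenyl)-2,3-dihydrobenzofuran-3-carboxylate (2,3-cis) | C=CCOc1ccc2c(c1)O[C@H](c1cc(OC)c(OC)c(OC)c1)[C@@H]2C(=O)OC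
F5 | step 6 | (2S,3S)-3-methyl-2-(3,4,5-trimethoxyphenyl)-2,3-dihydrobenzofuran-6-ol | Oc1ccc2c(c1)O[C@H](c1cc(OC)c(OC)c(OC)c1)[C@H]2C
F6 | step 6 | (2S,3S)-5-bromo-3-methyl-2-(3,4,5-trimethoxyphenyl)-2,3-dihydrobenzofuran-6-ol | Brc1cc2c(cc1O)O[C@H](c1cc(OC)c(OC)c(OC)c1)[C@H]2C
F7 | step 2 | racemic 7-(allyloxy)-2-(3,4,5-trimethoxyphenyl)chroman-4-one | C=CCOc1ccc2c(c1)OC(c1cc(OC)c(OC)c(OC)c1)CC2=O
F8 | step 2 | (2R,4R)-7-(allyloxy)-2-(3,4,5-trimethoxyphenyl)chroman-4-ol (2,4-cis) | C=CCOc1ccc2c(c1)O[C@@H](c1cc(OC)c(OC)c(OC)c1)C[C@H]2O
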